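**Plan**

1. Retrosynthetic cuts: C8–C9 epoxide oxygen (C7-OH-directed epoxidation of a Z-olefin); lactone bonds O2–C3 and C3–C4 (carbonylative closure of an alkynol, C3 from CO); C12–C13 (acetylide + epoxy aldehyde); C4≡C12 (from a C4 carboxyl).
2. Central cut: the ring-fusion bond C4a–C11a, opened retro-[3,3] to an 11-membered lactone (C4 acyl, O on C19).
3. Enabling feature: the exocyclic methylene C11=C19 lies γ,δ to C4 across the fusion bond (C19=C11–C11a–C4a–C4), so the nine-membered carbocycle is the Claisen ring-contraction product of a lactone that ties C4 to C19.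
4. Forward order: C4–C9 alkyne + C10/C11/C19/C11a/C1 allylic bromide → Z-skipped-diene seco acid → 11-membered lactone → nine-membered ring (key step) → δ-lactone → 8,9-epoxide.
5. Stereochemistry: C7 and C14 from Sharpless epoxidations; C4a/C11a from a chair boron-enolate Claisen (trans from enolate and olefin geometry, absolute sense from a chiral controller); C13 by Felkin–Anh addition; C4=C12 (E) by syn-acylpalladation; C8/C9 by syn vanadium-directed epoxidation.

Key step: step 14

Remark: locants C1–C19 are xenicane locants (C1 lactone OCH2, C3 lactone C=O, C4 alkylidene carbon, C4a/C11a ring fusion, C7 carbinol with methyl C18, C8/C9 epoxide, C11 bearing =C19H2, C12–C15 side chain).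
Remark: the controller in step 14 has to deliver the (4aS,11aR) pair; its facial sense is to be established on the first run.
Remark: 1 and 11 are taken as catalogue compounds.

**Route**

Step 1
Reactants: 1 tert-butyl(hex-5-yn-1-yloxy)dimethylsilane
Product: 3 (2E)-7-[(tert-butyldimethylsilyl)oxy]-3-methylhept-2-en-1-ol, via alkenylalane 2 (not isolated)
Conditions: Me3Al, Cp2ZrCl2 (cat.), CH2Cl2, 0 °C to rt; then n-BuLi, (CH2O)n, THF, −78 °C to rt; 1 M HCl
Reagents that add atoms: trimethylaluminium C[Al](C)C; formaldehyde (as paraformaldehyde) C=O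
Why: Zr-catalysed Negishi syn-carboalumination puts the methyl (C18) on the internal carbon (C7) and Al on C8 cis to it, and the alanate is hydroxymethylated with retention to the (E)-allylic alcohol.

Step 2
Reactants: 3 (2E)-7-[(tert-butyldimethylsilyl)oxy]-3-methylhept-2-en-1-ol
Product: 4 [(2S,3S)-3-{4-[(tert-butyldimethylsilyl)oxy]butyl}-3-methyloxiran-2-yl]methanol
Conditions: Ti(OiPr)4 (cat.), L-(+)-diethyl tartrate (cat.), t-BuOOH, 4 Å MS, CH2Cl2, −20 °C
Reagents that add atoms: tert-butyl hydroperoxide CC(C)(C)OO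
Why: Sharpless asymmetric epoxidation of a geraniol-type (E)-allylic alcohol; L-(+)-tartrate should give the (2S,3S)-epoxide, which fixes C7 as S.

Step 3
Reactants: 4 [(2S,3S)-3-{4-[(tert-butyldimethylsilyl)oxy]butyl}-3-methyloxiran-2-yl]methanol
Product: 5 tert-butyl{4-[(2S,3R)-3-(chloromethyl)-2-methyloxiran-2-yl]butoxy}dimethylsilane
Conditions: PPh3, CCl4, NaHCO3, reflux
Reagents that add atoms: carbon tetrachloride ClC(Cl)(Cl)Cl
Why: Appel chlorination of the primary alcohol under neutral conditions leaves the epoxide and both stereocentres untouched.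

Step 4
Reactants: 5 tert-butyl{4-[(2S,3R)-3-(chloromethyl)-2-methyloxiran-2-yl]butoxy}dimethylsilane
Product: 7 (3S)-7-[(tert-butyldimethylsilyl)oxy]-3-methylhept-1-yn-3-ol, via chloroalkenyl alkoxide 6 (not isolated)
Conditions: LDA (3.5 equiv), THF, −35 °C; aq. NH4Cl
Reagents that add atoms: none
Why: base-induced double elimination of a 2,3-epoxy chloride (epoxide opening, then dehydrochlorination) gives the terminal propargylic alcohol; the C7–O bond is never broken, so configuration is retained.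

Step 5
Reactants: 7 (3S)-7-[(tert-butyldimethylsilyl)oxy]-3-methylhept-1-yn-3-ol
Product: 8 (3S)-3,7-bis[(tert-butyldimethylsilyl)oxy]-3-methylhept-1-yne
Conditions: TBSOTf, 2,6-lutidine, CH2Cl2, 0 °C
Reagents that add atoms: tert-butyldimethylsilyl triflate CC(C)(C)[Si](C)(C)OS(=O)(=O)C(F)(F)F
Why: silyl triflate silylation of the tertiary alcohol, which must be masked so that it cannot form a δ-lactone with C4 in step 13.

Step 6
Reactants: 8 (3S)-3,7-bis[(tert-butyldimethylsilyl)oxy]-3-methylhept-1-yne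
Product: 9 (5S)-5-[(tert-butyldimethylsilyl)oxy]-5-methylhept-6-yn-1-ol
Conditions: PPTS (cat.), MeOH, rt
Reagents that add atoms: none
Why: acid-catalysed methanolysis should cleave the unhindered primary silyl ether well before the tertiary one.

Step 7
Reactants: 10 ethyl acrylate; 11 2-[(4-methoxyphenyl)methoxy]acetaldehyde
Product: 12 ethyl 3-hydroxy-4-[(4-methoxyphenyl)methoxy]-2-methylidenebutanoate (racemic)
Conditions: DABCO, dioxane/H2O, rt
Reagents that add atoms: none
Why: Morita–Baylis–Hillman reaction of an α-alkoxy aldehyde; the carbinol centre is removed in step 8, so no control is needed.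

Step 8
Reactants: 12 ethyl 3-hydroxy-4-[(4-methoxyphenyl)methoxy]-2-methylidenebutanoate
Product: 13 ethyl (2Z)-2-(bromomethyl)-4-[(4-methoxyphenyl)methoxy]but-2-enoate
Conditions: NBS, Me2S, CH2Cl2, 0 °C to rt
Reagents that add atoms: N-bromosuccinimide O=C1CCC(=O)N1Br
Why: sulfonium activation of the MBH alcohol and SN2′ attack of bromide should give the (2Z)-bromomethyl enoate with CH2OPMB (C1) trans to the ester carbon (C19), the geometry step 14 needs.

Step 9
Reactants: 9 (5S)-5-[(tert-butyldimethylsilyl)oxy]-5-methylhept-6-yn-1-ol; 13 ethyl (2Z)-2-(bromomethyl)-4-[(4-methoxyphenyl)methoxy]but-2-enoate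
Product: 14 ethyl (2E,6S)-6-[(tert-butyldimethylsilyl)oxy]-10-hydroxy-2-{2-[(4-methoxyphenyl)methoxy]ethylidene}-6-methyldec-4-ynoate
Conditions: CuI (cat.), NaI (cat.), K2CO3, DMF, rt
Reagents that add atoms: none
Why: copper-acetylide allylic substitution at the primary carbon forms C9–C10 as a skipped enyne and keeps the trisubstituted olefin geometry.

Step 10
Reactants: 14 ethyl (2E,6S)-6-[(tert-butyldimethylsilyl)oxy]-10-hydroxy-2-{2-[(4-methoxyphenyl)methoxy]ethylidene}-6-methyldec-4-ynoate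
Product: 15 ethyl (2E,4Z,6S)-6-[(tert-butyldimethylsilyl)oxy]-10-hydroxy-2-{2-[(4-methoxyphenyl)methoxy]ethylidene}-6-methyldec-4-enoate
Conditions: H2 (1 atm), Lindlar catalyst, quinoline, EtOAc, rt
Reagents that add atoms: none
Why: Lindlar semi-hydrogenation gives the Z-C8=C9 olefin by syn hydrogen delivery without touching the trisubstituted enoate.

Step 11
Reactants: 15 ethyl (2E,4Z,6S)-6-[(tert-butyldimethylsilyl)oxy]-10-hydroxy-2-{2-[(4-methoxyphenyl)methoxy]ethylidene}-6-methyldec-4-enoate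
Product: 16 (5S,6Z,9E)-5-[(tert-butyldimethylsilyl)oxy]-9-(ethoxycarbonyl)-11-[(4-methoxyphenyl)methoxy]-5-methylundeca-6,9-dienoic acid
Conditions: TEMPO (cat.), PhI(OAc)2, MeCN/pH 7 buffer, rt
Reagents that add atoms: water O
Why: oxoammonium oxidation takes the only primary alcohol to the acid (C4) through the aldehyde hydrate and is inert to the olefins, PMB and silyl ethers.

Step 12
Reactants: 16 (5S,6Z,9E)-5-[(tert-butyldimethylsilyl)oxy]-9-(ethoxycarbonyl)-11-[(4-methoxyphenyl)methoxy]-5-methylundeca-6,9-dienoic acid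
Product: 17 (5S,6Z,9E)-5-[(tert-butyldimethylsilyl)oxy]-9-(hydroxymethyl)-11-[(4-methoxyphenyl)methoxy]-5-methylundeca-6,9-dienoic acid
Conditions: DIBAL-H (4.5 equiv), CH2Cl2/THF, −78 °C; Rochelle salt
Reagents that add atoms: none
Why: DIBAL 1,2-reduction of the conjugated ester to the allylic alcohol (C19); the acid is held as an aluminium carboxylate that should not be reduced at −78 °C.

Step 13
Reactants: 17 (5S,6Z,9E)-5-[(tert-butyldimethylsilyl)oxy]-9-(hydroxymethyl)-11-[(4-methoxyphenyl)methoxy]-5-methylundeca-6,9-dienoic acid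
Product: 18 (6S,7Z,10E)-6-[(tert-butyldimethylsilyl)oxy]-10-{2-[(4-methoxyphenyl)methoxy]ethylidene}-6-methyl-1-oxacycloundec-7-en-2-one
Conditions: 2-methyl-6-nitrobenzoic anhydride, DMAP, CH2Cl2 (2 mM, slow addition), rt
Reagents that add atoms: none
Why: Shiina macrolactonisation under high dilution; the Z-olefin and the sp2 C11 reduce transannular strain in the 11-membered ring, and the C7 silyl ether rules out the competing δ-lactone.

Step 14
Reactants: 18 (6S,7Z,10E)-6-[(tert-butyldimethylsilyl)oxy]-10-{2-[(4-methoxyphenyl)methoxy]ethylidene}-6-methyl-1-oxacycloundec-7-en-2-one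
Product: 20 (1S,2R,5Z,7S)-7-[(tert-butyldimethylsilyl)oxy]-2-{[(4-methoxyphenyl)methoxy]methyl}-7-methyl-3-methylidenecyclonon-5-ene-1-carboxylic acid, via boron ketene acetal 19 (not isolated)
Conditions: trans-2-bromo-1,3-bis{[3,5-bis(trifluoromethyl)phenyl]sulfonyl}-4,5-diphenyl-1,3,2-diazaborolidine (1.3 equiv, used as whichever enantiomer delivers 20; made from the bis-sulfonamide and BBr3, CH2Cl2, then evacuated), Et3N, toluene, −78 °C, then −20 to 4 °C; aq. acid
Reagents that add atoms: none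
Why: The bromoborane and Et3N enolise the lactone to the E(O) boron ketene acetal 19 (C5 cis to the ring oxygen, the geometry the ring accommodates), which undergoes a suprafacial [3,3] shift in which C4a bonds to the exocyclic alkylidene carbon C11a while C19–O breaks, so that C19 becomes the exocyclic methylene and C4 the carboxyl. The closest known reaction type is the ester-enolate (Ireland–)Claisen ring contraction of macrocyclic allylic lactones, including its enantioselective boron-enolate variant. The nine-membered carbocycle is closed transannularly (11-membered lactone contracted, with C4, O and C19 leaving the ring) through a chair transition state that carries the C5–C10 tether on an axial bond at C4a, i.e. with the gauche C5–C4a–C11a–C11 torsion that a nine-membered ring requires. With the E(O) enolate and the (E)-alkylidene (C1 anti to C19, pseudo-equatorial) this chair gives C4 and C1 trans, and the absolute sense (4aS,11aR) is set by the C2-symmetric sulfonamide controller, not by the remote C7 centre. The step needs chair over boat and reagent over substrate control; the first is favoured by the unstrained gauche tether, the second by the distance of C7 from the reacting termini.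

Step 15
Reactants: 20 (1S,2R,5Z,7S)-7-[(tert-butyldimethylsilyl)oxy]-2-{[(4-methoxyphenyl)methoxy]methyl}-7-methyl-3-methylidenecyclonon-5-ene-1-carboxylic acid
Product: 21 [(1S,2R,5Z,7S)-7-[(tert-butyldimethylsilyl)oxy]-2-{[(4-methoxyphenyl)methoxy]methyl}-7-methyl-3-methylidenecyclonon-5-en-1-yl]methanol
Conditions: LiAlH4, THF, 0 °C to rt; Fieser work-up
Reagents that add atoms: none
Why: hydride reduction of the acid to the primary alcohol; no stereocentre is involved and the ethers and olefins are inert.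

Step 16
Reactants: 21 [(1S,2R,5Z,7S)-7-[(tert-butyldimethylsilyl)oxy]-2-{[(4-methoxyphenyl)methoxy]methyl}-7-methyl-3-methylidenecyclonon-5-en-1-yl]methanol
Product: 23 tert-butyl{[(1S,2Z,6R,7S)-7-ethynyl-6-{[(4-methoxyphenyl)methoxy]methyl}-1-methyl-5-methylidenecyclonon-2-en-1-yl]oxy}dimethylsilane, via aldehyde 22 (not isolated)
Conditions: Dess–Martin periodinane, NaHCO3, CH2Cl2, 0 °C; filter; then dimethyl (1-diazo-2-oxopropyl)phosphonate, K2CO3, MeOH, 0 °C to rt
Reagents that add atoms: dimethyl (1-diazo-2-oxopropyl)phosphonate COP(=O)(OC)C(=[N+]=[N-])C(C)=O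
Why: Dess–Martin oxidation and Ohira–Bestmann homologation are telescoped so that the epimerisable C4a aldehyde is not isolated; the reagent supplies C12 and gives the C4≡C12 alkyne.

Step 17
Reactants: 24 3-methylbut-2-en-1-ol
Product: 25 [(2S)-3,3-dimethyloxiran-2-yl]methanol
Conditions: Ti(OiPr)4 (cat.), L-(+)-diethyl tartrate (cat.), t-BuOOH, 4 Å MS, CH2Cl2, −20 °C
Reagents that add atoms: tert-butyl hydroperoxide CC(C)(C)OO
Why: Sharpless asymmetric epoxidation of prenol; L-(+)-tartrate should give the (S)-epoxide, which becomes C14.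

Step 18
Reactants: 25 [(2S)-3,3-dimethyloxiran-2-yl]methanol
Product: 26 (2R)-3,3-dimethyloxirane-2-carbaldehyde
Conditions: Dess–Martin periodinane, NaHCO3, CH2Cl2, 0 °C; used as a filtered solution
Reagents that add atoms: none
Why: neutral oxidation to the volatile epoxy aldehyde without epimerisation (the descriptor changes only by priority).

Step 19
Reactants: 23 tert-butyl{[(1S,2Z,6R,7S)-7-ethynyl-6-{[(4-methoxyphenyl)methoxy]methyl}-1-methyl-5-methylidenecyclonon-2-en-1-yl]oxy}dimethylsilane; 26 (2R)-3,3-dimethyloxirane-2-carbaldehyde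
Product: 28 C13 triethylsilyl ether of the (13S,14S)-propargylic epoxy alcohol, via lithium alkoxide 27 (not isolated)
Conditions: n-BuLi, THF, −78 °C; 26, −90 °C; then Et3SiCl, imidazole, −78 to 0 °C
Reagents that add atoms: chlorotriethylsilane CC[Si](Cl)(CC)CC
Why: Felkin–Anh addition of the lithium acetylide anti to the epoxide C–O bond should give the erythro (13S,14S) alcohol, reinforced by the methyl cis to the formyl group; the alkoxide is silylated in the same flask.

Step 20
Reactants: 28 C13 triethylsilyl ether of the (13S,14S)-propargylic epoxy alcohol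
Product: 29 C1 primary alcohol (28 without the 4-methoxybenzyl group)
Conditions: DDQ, CH2Cl2/pH 7 buffer, 0 °C to rt
Reagents that add atoms: none
Why: oxidative cleavage of the PMB ether frees only the C1 hydroxyl; the silyl ethers, epoxide, alkyne and olefins are stable to buffered DDQ.

Step 21
Reactants: 29 C1 primary alcohol
Product: 30 (4aS,7S,11aR,13S,14S,8Z,4(12)E)-7-O-TBS-13-O-TES 8,9-ene lactone
Conditions: PdI2 (5 mol%), PBu3 (10 mol%), CO (7 bar), MeCN, 70 °C
Reagents that add atoms: carbon monoxide [C-]#[O+]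
Why: palladium-catalysed cyclocarbonylation of an alkynol: the alkoxycarbonyl-palladium formed at O1 adds syn across C4≡C12 (6-exo-dig) and protodepalladation with retention leaves H12 cis to the C3 carbonyl, i.e. the (E)-alkylidene δ-lactone.

Step 22
Reactants: 30 (4aS,7S,11aR,13S,14S,8Z,4(12)E)-7-O-TBS-13-O-TES 8,9-ene lactone
Product: 31 (4aS,7S,11aR,13S,14S,8Z,4(12)E)-7,13-dihydroxy 8,9-ene lactone
Conditions: HF·pyridine, pyridine, THF, 0 °C to rt
Reagents that add atoms: none
Why: buffered fluoride removes both silyl ethers without opening the trisubstituted epoxide or adding to the alkylidene lactone.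

Step 23
Reactants: 31 (4aS,7S,11aR,13S,14S,8Z,4(12)E)-7,13-dihydroxy 8,9-ene lactone
Product: 32 CNP0147265.1 (4aS,7S,8R,9R,11aR,13S,14S)
Conditions: VO(acac)2 (cat.), t-BuOOH, CH2Cl2, 0 °C to rt
Reagents that add atoms: tert-butyl hydroperoxide CC(C)(C)OO
Why: vanadium-catalysed hydroxyl-directed epoxidation of the (Z)-cyclononenyl tertiary allylic alcohol should deliver oxygen syn to C7-OH, giving the cis-8,9-epoxide (8R,9R); the enoate C4=C12 and the undirected C11=C19 should not react.

**Compound list**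

1 | tert-butyl(hex-5-yn-1-yloxy)dimethylsilane | C#CCCCCO[Si](C)(C)C(C)(C)C | starting material
2 | (E)-{6-[(tert-butyldimethylsilyl)oxy]-2-methylhex-1-en-1-yl}dimethylalane | C[Al](C)/C=C(\C)CCCCO[Si](C)(C)C(C)(C)C | intermediate
3 | (2E)-7-[(tert-butyldimethylsilyl)oxy]-3-methylhept-2-en-1-ol | OC/C=C(\C)CCCCO[Si](C)(C)C(C)(C)C | intermediate
4 | [(2S,3S)-3-{4-[(tert-butyldimethylsilyl)oxy]butyl}-3-methyloxiran-2-yl]methanol | OC[C@@H]1O[C@@]1(C)CCCCO[Si](C)(C)C(C)(C)C | intermediate
5 | tert-butyl{4-[(2S,3R)-3-(chloromethyl)-2-methyloxiran-2-yl]butoxy}dimethylsilane | ClC[C@@H]1O[C@@]1(C)CCCCO[Si](C)(C)C(C)(C)C | intermediate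
6 | lithium (3S)-7-[(tert-butyldimethylsilyl)oxy]-1-chloro-3-methylhept-1-en-3-olate (olefin geometry undefined) | ClC=C[C@@](C)([O-])CCCCO[Si](C)(C)C(C)(C)C.[Li+] | intermediate
7 | (3S)-7-[(tert-butyldimethylsilyl)oxy]-3-methylhept-1-yn-3-ol | C#C[C@@](C)(O)CCCCO[Si](C)(C)C(C)(C)C | intermediate
8 | (3S)-3,7-bis[(tert-butyldimethylsilyl)oxy]-3-methylhept-1-yne | C#C[C@@](C)(O[Si](C)(C)C(C)(C)C)CCCCO[Si](C)(C)C(C)(C)C | intermediate
9 | (5S)-5-[(tert-butyldimethylsilyl)oxy]-5-methylhept-6-yn-1-ol | C#C[C@@](C)(O[Si](C)(C)C(C)(C)C)CCCCO | intermediate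
10 | ethyl acrylate | C=CC(=O)OCC | starting material
11 | 2-[(4-methoxyphenyl)methoxy]acetaldehyde | O=CCOCc1ccc(OC)cc1 | starting material
12 | ethyl 3-hydroxy-4-[(4-methoxyphenyl)methoxy]-2-methylidenebutanoate (racemic) | C=C(C(=O)OCC)C(O)COCc1ccc(OC)cc1 | intermediate
13 | ethyl (2Z)-2-(bromomethyl)-4-[(4-methoxyphenyl)methoxy]but-2-enoate | CCOC(=O)/C(CBr)=C/COCc1ccc(OC)cc1 | intermediate
14 | ethyl (2E,6S)-6-[(tert-butyldimethylsilyl)oxy]-10-hydroxy-2-{2-[(4-methoxyphenyl)methoxy]ethylidene}-6-methyldec-4-ynoate | CCOC(=O)/C(CC#C[C@@](C)(O[Si](C)(C)C(C)(C)C)CCCCO)=C/COCc1ccc(OC)cc1 | intermediate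
15 | ethyl (2E,4Z,6S)-6-[(tert-butyldimethylsilyl)oxy]-10-hydroxy-2-{2-[(4-methoxyphenyl)methoxy]ethylidene}-6-methyldec-4-enoate | CCOC(=O)/C(C/C=C\[C@@](C)(O[Si](C)(C)C(C)(C)C)CCCCO)=C/COCc1ccc(OC)cc1 | intermediate
16 | (5S,6Z,9E)-5-[(tert-butyldimethylsilyl)oxy]-9-(ethoxycarbonyl)-11-[(4-methoxyphenyl)methoxy]-5-methylundeca-6,9-dienoic acid | CCOC(=O)/C(C/C=C\[C@@](C)(O[Si](C)(C)C(C)(C)C)CCCC(=O)O)=C/COCc1ccc(OC)cc1 | intermediate
17 | (5S,6Z,9E)-5-[(tert-butyldimethylsilyl)oxy]-9-(hydroxymethyl)-11-[(4-methoxyphenyl)methoxy]-5-methylundeca-6,9-dienoic acid | OC/C(C/C=C\[C@@](C)(O[Si](C)(C)C(C)(C)C)CCCC(=O)O)=C/COCc1ccc(OC)cc1 | intermediate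
18 | (6S,7Z,10E)-6-[(tert-butyldimethylsilyl)oxy]-10-{2-[(4-methoxyphenyl)methoxy]ethylidene}-6-methyl-1-oxacycloundec-7-en-2-one | O=C1CCC[C@](C)(O[Si](C)(C)C(C)(C)C)/C=C\C/C(=C\COCc2ccc(OC)cc2)CO1 | intermediate
19 | E(O) boron ketene acetal of 18 bound to the trans-diazaborolidine (one enantiomer; the controller is drawn without stereodescriptors) | O1C/C(=C/COCc2ccc(OC)cc2)C/C=C\[C@@](C)(O[Si](C)(C)C(C)(C)C)CC/C=C1/OB1N(S(=O)(=O)c2cc(C(F)(F)F)cc(C(F)(F)F)c2)C(c2ccccc2)C(c2ccccc2)N1S(=O)(=O)c1cc(C(F)(F)F)cc(C(F)(F)F)c1 | intermediate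
20 | (1S,2R,5Z,7S)-7-[(tert-butyldimethylsilyl)oxy]-2-{[(4-methoxyphenyl)methoxy]methyl}-7-methyl-3-methylidenecyclonon-5-ene-1-carboxylic acid | C=C1C/C=C\[C@@](C)(O[Si](C)(C)C(C)(C)C)CC[C@H](C(=O)O)[C@H]1COCc1ccc(OC)cc1 | intermediate
21 | [(1S,2R,5Z,7S)-7-[(tert-butyldimethylsilyl)oxy]-2-{[(4-methoxyphenyl)methoxy]methyl}-7-methyl-3-methylidenecyclonon-5-en-1-yl]methanol | C=C1C/C=C\[C@@](C)(O[Si](C)(C)C(C)(C)C)CC[C@H](CO)[C@H]1COCc1ccc(OC)cc1 | intermediate
22 | (1S,2R,5Z,7S)-7-[(tert-butyldimethylsilyl)oxy]-2-{[(4-methoxyphenyl)methoxy]methyl}-7-methyl-3-methylidenecyclonon-5-ene-1-carbaldehyde | C=C1C/C=C\[C@@](C)(O[Si](C)(C)C(C)(C)C)CC[C@H](C=O)[C@H]1COCc1ccc(OC)cc1 | intermediate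
23 | tert-butyl{[(1S,2Z,6R,7S)-7-ethynyl-6-{[(4-methoxyphenyl)methoxy]methyl}-1-methyl-5-methylidenecyclonon-2-en-1-yl]oxy}dimethylsilane | C=C1C/C=C\[C@@](C)(O[Si](C)(C)C(C)(C)C)CC[C@H](C#C)[C@H]1COCc1ccc(OC)cc1 | intermediate
24 | 3-methylbut-2-en-1-ol | CC(C)=CCO | starting material
25 | [(2S)-3,3-dimethyloxiran-2-yl]methanol | OC[C@@H]1OC1(C)C | intermediate
26 | (2R)-3,3-dimethyloxirane-2-carbaldehyde | O=C[C@@H]1OC1(C)C | intermediate
27 | lithium alkoxide of the (13S,14S)-propargylic epoxy alcohol formed from 23 and 26 | C=C1C/C=C\[C@@](C)(O[Si](C)(C)C(C)(C)C)CC[C@H](C#C[C@H]([O-])[C@@H]2OC2(C)C)[C@H]1COCc1ccc(OC)cc1.[Li+] | intermediate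
28 | C13 triethylsilyl ether: 23 carrying at the alkyne terminus (1S)-1-[(2S)-3,3-dimethyloxiran-2-yl]-1-[(triethylsilyl)oxy]methyl | C=C1C/C=C\[C@@](C)(O[Si](C)(C)C(C)(C)C)CC[C@H](C#C[C@H](O[Si](CC)(CC)CC)[C@@H]2OC2(C)C)[C@H]1COCc1ccc(OC)cc1 | intermediate
29 | C1 primary alcohol: 28 with the 4-methoxybenzyl ether replaced by OH | C=C1C/C=C\[C@@](C)(O[Si](C)(C)C(C)(C)C)CC[C@H](C#C[C@H](O[Si](CC)(CC)CC)[C@@H]2OC2(C)C)[C@H]1CO | intermediate
30 | (4aS,7S,11aR,13S,14S,8Z,4(12)E)-7-O-TBS-13-O-TES 8,9-ene lactone (target skeleton with C8=C9 in place of the epoxide) | C=C1C/C=C\[C@@](C)(O[Si](C)(C)C(C)(C)C)CC[C@@H]2/C(=C\[C@H](O[Si](CC)(CC)CC)[C@@H]3OC3(C)C)C(=O)OC[C@@H]12 | intermediate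
31 | (4aS,7S,11aR,13S,14S,8Z,4(12)E)-7,13-dihydroxy 8,9-ene lactone | C=C1C/C=C\[C@@](C)(O)CC[C@@H]2/C(=C\[C@H](O)[C@@H]3OC3(C)C)C(=O)OC[C@@H]12 | intermediate
32 | CNP0147265.1 (4aS,7S,8R,9R,11aR,13S,14S; 4(12)E) | C=C1C[C@H]2O[C@H]2[C@@](C)(O)CC[C@@H]2/C(=C\[C@H](O)[C@@H]3OC3(C)C)C(=O)OC[C@@H]12 | target

**Count**

Total steps: 23. Longest linear sequence: 19 (steps 1–6, 9–16, 19–23).

**Steps most likely to fail**

1. Step 14. The medium ring may force a boat transition state (cis fusion), the face selection by the controller may be eroded by the macrocycle, or enolisation of the hindered lactone may be slow. Fallback, from 9 and 13, back at 20: the same [3,3] event is run on an open-chain ester and the ring is closed afterwards. Alkyne 9 is semi-hydrogenated (H2, Lindlar) to (5S)-5-[(tert-butyldimethylsilyl)oxy]-5-methylhept-6-en-1-ol F1 and oxidised (TEMPO, PhI(OAc)2) to (5S)-5-[(tert-butyldimethylsilyl)oxy]-5-methylhept-6-enoic acid F2. Bromide 13 is coupled with tributyl(vinyl)stannane (Pd2(dba)3, AsPh3) to ethyl (2E)-4-[(4-methoxyphenyl)methoxy]-2-(prop-2-en-1-yl)but-2-enoate F3 and reduced (DIBAL-H) to (2E)-4-[(4-methoxyphenyl)methoxy]-2-(prop-2-en-1-yl)but-2-en-1-ol F4. Esterification (EDC, DMAP) gives the allylic ester F5. Its boron-enolate Ireland–Claisen rearrangement with the (4R,5R)-bromodiazaborolidine controller (facial sense assumed; if it is the opposite, the (S,S)-controller is used instead), now through an unconstrained chair, gives (2S,3R)-2-{(3S)-3-[(tert-butyldimethylsilyl)oxy]-3-methylpent-4-en-1-yl}-3-{[(4-methoxyphenyl)methoxy]methyl}-4-methylidenehept-6-enoic acid F6. Ring-closing metathesis (second-generation Ru carbene, high dilution) then forms C8=C9, Z by ring size, and gives 20.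

2. Step 21. The alkoxycarbonyl-palladium may fail to insert the hindered internal alkyne, or iodide and heat may damage the epoxide or the propargylic silyl ether. Fallback, from 29, back at 30: the same syn addition is done stepwise with silicon as the tether. Alcohol 29 is silylated (Me2SiHCl, Et3N) to the dimethylsilyl ether F7. Platinum(0)-catalysed intramolecular syn-hydrosilylation (6-exo-dig) gives the cyclic vinylsiloxane F8 with Si on C4 and H on C12. Iododesilylation with retention (N-iodosuccinimide, MeCN) gives the (E)-vinyl iodide F9 with free C1-OH. Carbonylative lactonisation (Pd(PPh3)4, CO 1 atm, Et3N, THF, 50 °C) closes the lactone to 30 with the same geometry.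

3. Step 13. Activation of the acid may lead to dimers and oligomers instead of the strained 11-membered ring. Fallback, from 17, back at 18: the polarity of the ring closure is reversed by a Mitsunobu macrolactonisation (PPh3, DIAD, toluene, high dilution), in which the primary allylic C19 hydroxyl is activated and the carboxylate is the nucleophile; no new compound is formed on the way.

**Further compounds**

F1 | step 14 | (5S)-5-[(tert-butyldimethylsilyl)oxy]-5-methylhept-6-en-1-ol | C=C[C@@](C)(O[Si](C)(C)C(C)(C)C)CCCCO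
F2 | step 14 | (5S)-5-[(tert-butyldimethylsilyl)oxy]-5-methylhept-6-enoic acid | C=C[C@@](C)(O[Si](C)(C)C(C)(C)C)CCCC(=O)O
F3 | step 14 | ethyl (2E)-4-[(4-methoxyphenyl)methoxy]-2-(prop-2-en-1-yl)but-2-enoate | CCOC(=O)/C(CC=C)=C/COCc1ccc(OC)cc1
F4 | step 14 | (2E)-4-[(4-methoxyphenyl)methoxy]-2-(prop-2-en-1-yl)but-2-en-1-ol | OC/C(CC=C)=C/COCc1ccc(OC)cc1
F5 | step 14 | (2E)-4-[(4-methoxyphenyl)methoxy]-2-(prop-2-en-1-yl)but-2-en-1-yl (5S)-5-[(tert-butyldimethylsilyl)oxy]-5-methylhept-6-enoate | C=C[C@@](C)(O[Si](C)(C)C(C)(C)C)CCCC(=O)OC/C(CC=C)=C/COCc1ccc(OC)cc1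
F6 | step 14 | (2S,3R)-2-{(3S)-3-[(tert-butyldimethylsilyl)oxy]-3-methylpent-4-en-1-yl}-3-{[(4-methoxyphenyl)methoxy]methyl}-4-methylidenehept-6-enoic acid | C=C[C@@](C)(O[Si](C)(C)C(C)(C)C)CC[C@H](C(=O)O)[C@@H](COCc1ccc(OC)cc1)C(=C)CC=C
F7 | step 21 | dimethylsilyl ether of 29 | C=C1C/C=C\[C@@](C)(O[Si](C)(C)C(C)(C)C)CC[C@H](C#C[C@H](O[Si](CC)(CC)CC)[C@@H]2OC2(C)C)[C@H]1CO[SiH](C)C
F8 | step 21 | cyclic vinylsiloxane (30 with SiMe2 in place of C3=O) | C=C1C/C=C\[C@@](C)(O[Si](C)(C)C(C)(C)C)CC[C@@H]2/C(=C\[C@H](O[Si](CC)(CC)CC)[C@@H]3OC3(C)C)[Si](C)(C)OC[C@@H]12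
F9 | step 21 | (E)-vinyl iodide with iodine on C4 and free C1-OH | C=C1C/C=C\[C@@](C)(O[Si](C)(C)C(C)(C)C)CC[C@H](/C(I)=C\[C@H](O[Si](CC)(CC)CC)[C@@H]2OC2(C)C)[C@H]1CO
F0 | step 13 | none | none
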